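The runs come from a simulation with constants of no real substance; noise was put on by code.

Which flask holds the most left-handed product after 2.0 h, which the least, and how much does each hold?

common to all: left-handed substrate 0.050 M; right-handed substrate 0.050 M

|  | reagent | free catalyst | remark | time |
|---|---|---|---|---|
| larch | 0.86 equiv | 0.3 mol% | run made earlier |  |
| cedar | 4.6 equiv | 0.3 mol% | run made earlier |  |
| maple | 1 equiv | 0.37 mol% | run made earlier |  |
| Friday's | 1.00 equiv | 0.3 mol% |  | 2.0 h |
| Wednesday's | 4.00 equiv | 1.2 mol% |  | 2.0 h |
| Monday's | 0.670 equiv | 0.5 mol% |  | 2.0 h |
| Tuesday's | 1.50 equiv | 0.6 mol% |  | 2.0 h |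
| Saturday's | 2.00 equiv | 0.1 mol% |  | 2.0 h |

| run | time / min | left-handed product / % |
|---|---|---|
| larch | 15.0 | 9 |
| larch | 30.0 | 12 |
| larch | 40.0 | 14 |
| larch | 60.0 | 19 |
| larch | 80.0 | 19 |
| cedar | 15.0 | 28 |
| cedar | 30.0 | 35 |
| cedar | 40.0 | 34 |
| cedar | 60.0 | 36 |
| cedar | 80.0 | 36 |
| maple | 8.00 | 10 |
| maple | 20.0 | 16 |
| maple | 40.0 | 20 |
| maple | 60.0 | 21 |
| maple | 80.0 | 20 |

(readings scatter by 2 percentage points)

* the flasks by amount of left-handed product, in percent of the left-handed substrate and right-handed substrate together charged, highest first, at 2.0 h (Friday's / Wednesday's / Monday's / Tuesday's / Saturday's)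
* the amount of left-handed product, in percent of the left-handed substrate and right-handed substrate together charged of the flask you put first, at 2.0 h
* the amount of left-handed product, in percent of the left-handed substrate and right-handed substrate together charged of the flask you put last, at 2.0 h

I read the runs as a ladder of times. The fastest rung was the start of cedar: 28 % of left-handed product at 15.0 min meant left-handed substrate fell on average at 0.0547 /min, a half-life of 12.7 min. The next rung was the stall, since cedar's readings stopped rising by 30.0 min, near 36 %, which by that reading left unreacted left-handed substrate equal to 14.0 % of the two substrates charged together. The asked time came last, later than that stall.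

I took the stall for the end of the catalyst's working life and carried the reach, the natural logarithm of left-handed substrate charged over left-handed substrate unreacted at the stall: 1.27 in cedar. In a pseudo-first-order picture with equal working life, the reach scales with [reagent] times [free catalyst]. Wednesday's has 3.48 times cedar's [reagent] times [free catalyst], so I reckoned its half-life at 3.64 min, shorter than cedar's stall time, and its reach at 4.43. That gave me 49.4 % of left-handed product in Wednesday's, against a ceiling of half of the charge, the left-handed substrate's share.

The forecast ran Wednesday's > Tuesday's > Friday's > Monday's > Saturday's, with 34.5 % on top (32 % to 37 %) and 15 % last (9 % to 18 %). Its ground was “That looks like a true equilibrium”. My figure for Wednesday's stood above its range.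

The flasks ran Wednesday's > Tuesday's > Friday's > Monday's > Saturday's, with 48.6 % in Wednesday's and 16.7 % in Saturday's.

    reagent + free catalyst + right-handed substrate → free catalyst + right-handed product (k = 17.0 /M²/s)
    reagent + free catalyst + left-handed substrate → free catalyst + left-handed product (k = 41.0 /M²/s)
    2 free catalyst → spent catalyst B (k = 0.680 /M/s)
    reagent + free catalyst → spent catalyst A (k = 0.00430 /M/s)

Wednesday's reach came out at 3.58 against my 4.43. With the other concentrations held at their charge, its reagent had a half-life of 0.16 h by the making of left-handed product alone, against 0.38 h by the making of right-handed product alone, and at 2.00 h Wednesday's held 1.36 % of left-handed substrate against 11.2 % of right-handed substrate. Tuesday's, reckoned from cedar's reach in the same way, came to 0.830, or 28.2 % of left-handed product, and the flask gave 34.4 %.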